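**Retrosynthetic overview**
- The target is reached by acid hydrolysis of a 2-(dimethoxymethyl)pyrrole; the pyrrole is the only ring and is closed last (N–C5) from a γ-imino aldehyde.
- The γ-imino aldehyde comes from deoxygenation of a γ-nitro aldehyde, so the nitro nitrogen becomes the ring nitrogen.
- Key disconnection C2–C3: the nitronate of 1,1-dimethoxy-2-nitroethane, a masked acyl anion that already carries N and the protected formyl carbon, adds to the β-carbon of (E)-tetracos-2-enal.
- The enal comes from docosan-1-ol by one-pot oxidation and Wittig two-carbon extension.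

Assumption: the side chain in the SMILES is n-henicosyl (21 carbons) and the molecule has no stereocentre, so the target is achiral and no enantiomer has to be selected; the stereocentres that appear in the nitro aldehyde are left uncontrolled because both become sp2 in the pyrrole.

**Route**

Step 1
Reactants: 1 docosan-1-ol; 2 (triphenylphosphoranylidene)acetaldehyde
Product: 4 (E)-tetracos-2-enal, via docosanal 3 (not isolated)
Conditions: (2,2,6,6-tetramethylpiperidin-1-yl)oxyl (10 mol %), PhI(OAc)2 (1.1 equiv), CH2Cl2, 35 °C; then 2 (1.2 equiv), CH2Cl2 exchanged for toluene, 80 °C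
Reagents that add atoms: none
Why: Oxoammonium (nitroxyl/PhI(OAc)2) oxidation stops at the aldehyde and is followed in the same flask by a Wittig olefination, in which the stabilised formyl ylide reacts faster with saturated aldehyde 3 than with the conjugated product and gives the E-alkene; no stereocentre is formed.

Step 2
Reactants: 4 (E)-tetracos-2-enal; 5 1,1-dimethoxy-2-nitroethane
Product: 6 3-(2,2-dimethoxy-1-nitroethyl)tetracosanal
Conditions: 5 (1.5 equiv), (S)-2-[diphenyl(trimethylsilyloxy)methyl]pyrrolidine (10 mol %, chirality irrelevant), PhCO2H (20 mol %), CH2Cl2/MeOH 3:1, 20 °C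
Reagents that add atoms: none
Why: Iminium-catalysed nitro-Michael addition in which the nitronate of 5 acts as a masked acyl anion for the future ring carbon C2 and attacks the β-carbon of the iminium ion of 4, joining two inherently electrophilic carbons and creating the 1,4-relationship between C2 and C5 with full atom economy; the two new stereocentres form as a mixture on purpose because both are erased on aromatisation.

Step 3
Reactants: 6 3-(2,2-dimethoxy-1-nitroethyl)tetracosanal
Product: 9 3-henicosyl-1H-pyrrole-2-carbaldehyde, via 3-(2,2-dimethoxyethanimidoyl)tetracosanal 7 (not isolated), via 2-(dimethoxymethyl)-3-henicosyl-1H-pyrrole 8 (not isolated)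
Conditions: Bu3P (3 equiv), PhSSPh (1.5 equiv, sulfur mediator returned unchanged), THF, 20 to 50 °C; then 1 M aq. HCl, THF, 20 °C
Reagents that add atoms: water, O
Why: Phosphine/disulfide deoxygenation of the secondary nitro group (nitro-to-imine reduction, known for γ-nitro ketones) gives N–H ketimine 7, which undergoes Paal–Knorr-type cyclodehydration with the γ-aldehyde to pyrrole 8, and acid hydrolysis of the labile 2-(dimethoxymethyl) group then gives the aldehyde; no stereocentre remains.

**Compound list**
1 | docosan-1-ol | CCCCCCCCCCCCCCCCCCCCCCO | starting material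
2 | (triphenylphosphoranylidene)acetaldehyde | O=CC=P(c1ccccc1)(c1ccccc1)c1ccccc1 | starting material
3 | docosanal | CCCCCCCCCCCCCCCCCCCCCC=O | intermediate (not isolated)
4 | (E)-tetracos-2-enal | CCCCCCCCCCCCCCCCCCCCC/C=C/C=O | intermediate
5 | 1,1-dimethoxy-2-nitroethane | COC(OC)C[N+](=O)[O-] | starting material
6 | 3-(2,2-dimethoxy-1-nitroethyl)tetracosanal (mixture of diastereomers, stereocentres unassigned) | CCCCCCCCCCCCCCCCCCCCCC(CC=O)C(C(OC)OC)[N+](=O)[O-] | intermediate
7 | 3-(2,2-dimethoxyethanimidoyl)tetracosanal (racemic) | CCCCCCCCCCCCCCCCCCCCCC(CC=O)C(=N)C(OC)OC | intermediate (not isolated)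
8 | 2-(dimethoxymethyl)-3-henicosyl-1H-pyrrole | CCCCCCCCCCCCCCCCCCCCCc1cc[nH]c1C(OC)OC | intermediate (not isolated)
9 | 3-henicosyl-1H-pyrrole-2-carbaldehyde (achiral) | CCCCCCCCCCCCCCCCCCCCCc1cc[nH]c1C=O | target

**Step count**
Total steps: 3. Longest linear sequence: 3 steps (1 → 4 → 6 → 9).

**Steps most likely to fail, with fallbacks**

Step 2 is the riskiest. The nitronate of 5 is hindered and functionalised, so conjugate addition may be slow and 1,2-addition (Henry) to the aldehyde may compete. The fallback makes the same intermediate through the other bond (C3–C4), with a nitroalkene acting as an α-carbonyl cation equivalent. It sets out from docosan-1-ol 1, which is oxidised as in step 1 but worked up to isolate docosanal 3. Aldehyde 3 and nitro acetal 5 are condensed on basic Al2O3 (0 to 40 °C, no solvent), giving first the Henry adduct 1,1-dimethoxy-2-nitrotetracosan-3-ol F1 and then, by loss of water on the support, the nitroalkene 1,1-dimethoxy-2-nitrotetracos-2-ene F2. Acetaldehyde (5 equiv) is then added to F2 by enamine catalysis with (S)-2-[diphenyl(trimethylsilyloxy)methyl]pyrrolidine (20 mol %) in 1,4-dioxane at 20 °C, and protonation of the nitronate brings the route back at 6.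

Step 3 is next. The oxime-stage intermediate can close on the aldehyde to an N-hydroxypyrrole, and the aldehyde may be touched by thiol or phosphine; the reagent system is precedented for γ-nitro ketones, not γ-nitro aldehydes. The fallback sets out from 6 and works at the amine oxidation level instead. Zn dust in AcOH/EtOH (0 to 20 °C) reduces the nitro group to the amine, which condenses with the aldehyde to the cyclic imine 2-(dimethoxymethyl)-3-henicosyl-3,4-dihydro-2H-pyrrole F3. Dehydrogenation with activated MnO2 (toluene, 80 °C) gives pyrrole 8, where the route is rejoined before the acid hydrolysis to 9.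

Step 1 is the least risky. The formyl ylide is sluggish and can homologate the product a second time to the dienal, and the acetic acid formed in the oxidation may slow the olefination. The fallback sets out from 1, oxidised and isolated as 3. Horner–Wadsworth–Emmons olefination with triethyl phosphonoacetate (NaH, THF, 0 °C) gives ethyl (E)-tetracos-2-enoate F4, i-Bu2AlH (CH2Cl2, −78 °C) gives (E)-tetracos-2-en-1-ol F5, and MnO2 (CH2Cl2, 20 °C) brings the route back at 4.

**Further compounds**
F1 | step 2 | 1,1-dimethoxy-2-nitrotetracosan-3-ol (mixture of diastereomers) | CCCCCCCCCCCCCCCCCCCCCC(O)C(C(OC)OC)[N+](=O)[O-]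
F2 | step 2 | 1,1-dimethoxy-2-nitrotetracos-2-ene (E/Z mixture, geometry immaterial) | CCCCCCCCCCCCCCCCCCCCCC=C(C(OC)OC)[N+](=O)[O-]
F3 | step 3 | 2-(dimethoxymethyl)-3-henicosyl-3,4-dihydro-2H-pyrrole (mixture of diastereomers) | CCCCCCCCCCCCCCCCCCCCCC1CC=NC1C(OC)OC
F4 | step 1 | ethyl (E)-tetracos-2-enoate | CCCCCCCCCCCCCCCCCCCCC/C=C/C(=O)OCC
F5 | step 1 | (E)-tetracos-2-en-1-ol | CCCCCCCCCCCCCCCCCCCCC/C=C/CO
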